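# Proposed synthesis of CNP0108136.1 by ring-closing metathesis at C2=C3 and alkene shift into conjugation

Atom numbering used throughout: the carbocycle runs C1 (bearing the isopropenyl group), C2, C3=C4, C5, C6 (lactone O–CH), C7, C8 (bearing CO2Me), C9 (ketone), C10, C11 (ketone), C12–C13 (oxirane, methyl on C12), C14. C20 is the lactone carbonyl on C4.

## Analysis of the target

Target 21 is a fourteen-membered carbocycle (C1–C14) bridged between C4 and C6 by a γ-lactone (C4, C5, C6, O, C20). Its C3=C4 bond is exocyclic to the lactone and E, and the ring also carries a trisubstituted oxirane at C12–C13, an isopropenyl group on C1, a methyl ester on C8 and ketones at C9 and C11. There are five stereocentres, C1 (R), C6 (S), C8 (S), C12 (S) and C13 (S), in two clusters: C1/C12/C13, linked through C14, and C6/C8, linked through C7. The clusters are insulated from each other by C9–C11 on one side and C2–C5 on the other, so each needs its own chiral source. In the first cluster the oxirane holds C11 and C14 cis and its oxygen lies anti to the isopropenyl group, which is the arrangement of a trans-5-substituted 2,3-epoxycyclohexanone. C8 is the α-carbon of a β-keto ester and C10 lies between two ketones, so C8 is configurationally mobile and the C9–C11 array is acidic and enolised. The α,β-epoxy ketone is sensitive to acid, reductants and nucleophiles, and the alkylidene lactone is a Michael acceptor. The difficulty is to close a fourteen-membered ring that contains all of this without making stereocentres late and without forcing a trisubstituted conjugated alkene to form in the ring-closing event. The strategy rests on the fact that C3=C4 is the conjugated isomer of a disubstituted C2=C3 alkene. C2 is the carbon set free when the C11–C2 bond of a carvone-derived epoxy ketone is cut, so C1, C11, C12, C13 and C14 all come from one terpene.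

## Retrosynthetic reasoning

**Target 21 to macrocycle 20 (alkene transposition).** The C3=C4 bond is moved one position to C2=C3, which leaves a hydrogen on C4. This turns the ring alkene into a simple disubstituted, non-conjugated one. It also makes the C4 configuration and the C2=C3 geometry irrelevant, because the forward shift runs through the lactone dienolate and ends at the thermodynamic E-alkylidene lactone. The forward reaction needs an amidine base that reaches the doubly activated C4–H but not C1–H. The same medium equilibrates C8.

**Macrocycle 20 to seco diene 19 (C2=C3).** The ring is opened at C2=C3 into a vinyl group on C1 and a vinyl group on C4. This bond is chosen because two monosubstituted alkenes are the best case for a macrocyclising metathesis. A cut at C3=C4 would need an α-methylene lactone partner and would form a trisubstituted conjugated alkene. A cut in the C9–C11 region would need a strong-base macrocyclisation. The forward step has to engage the two vinyl groups and leave the isopropenyl group alone.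

**Seco diene 19 to ester 7 and keto ester 18 (C10–C11).** The chain is cut between the two stereo-clusters, with C11 as an ester and C10 as the terminal carbon of a polyanion. This is a Claisen coupling of the kind known for β-keto ester dianions. The lactone α-position is more acidic than the C10 methyl group, so the lactone must be enolised as well, and this is turned to use. Keto ester 18 carries the lactone as its base-stable conjugated ethylidene isomer. Kinetic protonation of the lactone dienolate at the end of the coupling produces the C4 vinyl group exactly when it is needed.

**Ester 7 back to (S)-carvone 1.** The C1 vinyl group comes from aldehyde 4 by methylenation with ylide 6, made from salt 5. Aldehyde 4 comes from ketol 3 by cleavage of the C11–C2 bond, which leaves C11 as the methyl ester and C2 as the aldehyde. Ketol 3 comes from epoxy ketone 2, which can only enolise toward C2. Epoxy ketone 2 comes from 1 by nucleophilic epoxidation, which sets C12 and C13 anti to the C1 substituent. The gain is that three stereocentres and the oxirane geometry are bought with one ring-controlled reaction.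

**Keto ester 18 back to D-glutamic acid 8.** The C7–C8 bond is cut to iodide 16 and methyl acetoacetate 17; this is a soft enolate alkylation that the conjugated lactone tolerates. The ethylidene group of 16 comes from an aldol–dehydration on silyl ether 11 (via 12, 13, 14 and alcohol 15). The C6 stereocentre comes from 8 through lactone acid 9 and alcohol 10, by diazotisation with retention.

## Alternatives that were turned down

**Alternative 1: three-component lactone annulation.**
- Disconnection: C4–C5, O–C20 and C3=C4.
- Forward key step: a phosphonoacetate anion opens terminal epoxide A2 at C5, the C6 alkoxide lactonises, and the phosphono lactone anion olefinates aldehyde A3 in the same flask, giving alkylidene lactone A1 with both arms attached.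
- For: it is convergent and makes the conjugated alkylidene lactone directly, with no isomerisation step. On that point it is stronger than the chosen route. The ketal in A2 also keeps the acidic diketone out of the flask.
- Against: A1 is still acyclic. The fourteen-membered ring would have to be closed afterwards at C10–C11 by a macrocyclic Claisen condensation of a methyl ketone enolate next to a Michael-accepting lactone with acidic C2–H. C8 would then need a regioselective carbomethoxylation on a macrocyclic triketone-like system. The olefination of a phosphono lactone is also not reliably E-selective.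
- Comparison: the chosen strategy closes the ring with a neutral, functional-group-tolerant catalyst and carries the C8 ester from the start, so only one step follows the ring closure.

**Alternative 2: Darzens macrocyclisation.**
- Disconnection: C12–C13 and the oxirane C13–O bond.
- Forward key step: a lithium amide enolises the α-chloro ketone of seco aldehyde A5 at C12; aldol addition to the C13 aldehyde closes the ring and the aldolate displaces chloride, giving macrocyclic epoxy ketone A4.
- For: ring and oxirane form in one operation, and the alkylidene lactone is already in place. On bond economy in the key step it is stronger.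
- Against: C12 and C13 are created during a macrocyclisation with no nearby controlling element, so up to four oxirane stereoisomers can form. The base also meets an enolisable aldehyde, acidic C2–H of the alkylidene lactone, and a β-silyloxy ester at C8/C9 that can eliminate. After the key step the C9 silyl ether must still be removed and oxidised to reach the diketone.
- Comparison: the chosen strategy takes C12 and C13 from the ring-controlled epoxidation of 1 and creates no stereocentre in its ring closure.

**Alternative 3: nitrile oxide–alkyne macrocyclisation.**
- Disconnection: C9–C10 and O–C11 of an isoxazole that masks the diketone.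
- Forward key step: the C9 aldoxime of A7 is oxidised to the nitrile oxide under high dilution and adds to the C10≡C11 alkyne, giving isoxazole-bridged macrocycle A6.
- For: the cycloaddition is a proven macrocyclisation with reliable regiochemistry, and the isoxazole removes all β-dicarbonyl acidity until the end. That is a real advantage over carrying the free diketone through a metathesis.
- Against: the nitrile oxide can also add to the isopropenyl group and to the alkylidene lactone. Unmasking needs N–O reduction (Mo(CO)6 or SmI2 type) and enaminone hydrolysis in the presence of an α,β-epoxy ketone and a conjugated lactone, both of which are reducible or acid-sensitive. C8 in A7 sits between an ester and an oxime and is as labile as in the target.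
- Comparison: the chosen strategy accepts the free diketone but has no reductive or acidic step after the ring is closed.

Key step: step 14

Remark on the chemistry: C8 (α-carbon of a β-keto ester) and C10 (between two ketones) enolise freely. Compounds 18–20 are therefore carried as C8 epimer and keto–enol mixtures, and the (8S) configuration of 21 is assumed to be the one favoured at equilibrium in the macrocycle, where step 15 sets it.

## Route

**Step 1**
Reactants: 1 (S)-carvone
Product: 2 (1S,4S,6S)-1-methyl-4-(prop-1-en-2-yl)-7-oxabicyclo[4.1.0]heptan-2-one (trans-carvone oxide)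
Conditions: 30% H2O2, aq. NaOH, MeOH, 0 °C
Reagents that add atoms: hydrogen peroxide, OO
Why: Weitz–Scheffer nucleophilic epoxidation; hydroperoxide adds axially to the enone face anti to the isopropenyl group, so the oxirane (C12, C13) forms trans to the C1 substituent, and the unactivated isopropenyl alkene is not touched.

**Step 2**
Reactants: 2 trans-carvone oxide
Product: 3 (1S,4R,6S)-3-hydroxy-1-methyl-4-(prop-1-en-2-yl)-7-oxabicyclo[4.1.0]heptan-2-one (both C3 epimers)
Conditions: KN(SiMe3)2, THF, −78 °C; 3-phenyl-2-(phenylsulfonyl)oxaziridine, −78 °C; sat. NH4Cl
Reagents that add atoms: 3-phenyl-2-(phenylsulfonyl)oxaziridine, O=S(=O)(N1OC1c1ccccc1)c1ccccc1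
Why: Davis α-hydroxylation of a ketone enolate; the ketone can enolise only toward the CH2 group because the other α-carbon is the quaternary oxirane carbon, and the oxaziridine does not oxidise the isopropenyl group. The carbinol configuration is irrelevant because this carbon becomes the aldehyde.

**Step 3**
Reactants: 3 α-ketol
Product: 4 methyl (2S,3S)-3-[(2R)-2-formyl-3-methylbut-3-en-1-yl]-2-methyloxirane-2-carboxylate
Conditions: Pb(OAc)4, MeOH–PhH (1:1), 0 °C; filtered and used at once
Reagents that add atoms: methanol, CO
Why: Criegee-type cleavage of an α-ketol by tetravalent lead; the ketone is taken up as its methyl hemiketal and the C–C bond breaks to give the methyl ester (C11) and the aldehyde (C2). No stereocentre is involved, and the cold, near-neutral conditions spare the enolisable C1–H.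

**Step 4**
Reactants: 4 aldehyde ester; 5 methyltriphenylphosphonium bromide
Product: 7 methyl (2S,3S)-3-[(2S)-2-ethenyl-3-methylbut-3-en-1-yl]-2-methyloxirane-2-carboxylate, via methylenetriphenylphosphorane 6 (not isolated)
Conditions: 5, KN(SiMe3)2, THF, 0 °C; then 4, −78 → 0 °C
Reagents that add atoms: none
Why: Wittig methylenation; the aldehyde reacts far faster than the hindered glycidic ester, and a slight deficit of base with addition of 4 to cold ylide keeps contact of the C1–H with base short.

**Step 5**
Reactants: 8 D-glutamic acid
Product: 9 (R)-5-oxooxolane-2-carboxylic acid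
Conditions: NaNO2, 2 M HCl, H2O, 0 °C → rt
Reagents that add atoms: none
Why: Diazotisation with double inversion (α-lactone, then opening by the γ-carboxyl group) gives the butyrolactone with net retention, which fixes C6.

**Step 6**
Reactants: 9 lactone acid
Product: 10 (R)-5-(hydroxymethyl)oxolan-2-one
Conditions: BH3·SMe2, THF, 0 °C → rt; then MeOH
Reagents that add atoms: none
Why: Borane reduces the carboxylic acid through its acyloxyborane much faster than it reduces the lactone.

**Step 7**
Reactants: 10 hydroxymethyl lactone
Product: 11 (R)-5-{[tert-butyl(dimethyl)silyl]oxymethyl}oxolan-2-one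
Conditions: tBuMe2SiCl, imidazole, CH2Cl2, rt
Reagents that add atoms: tert-butyldimethylsilyl chloride, CC(C)(C)[Si](C)(C)Cl
Why: Standard silylation of a primary alcohol; the ether keeps the oxygen from acting as nucleophile or leaving group during the enolate chemistry.

**Step 8**
Reactants: 11 silyl ether lactone
Product: 12 (5R)-5-{[tert-butyl(dimethyl)silyl]oxymethyl}-3-(1-hydroxyethyl)oxolan-2-one (diastereomer mixture)
Conditions: LiN(iPr)2, THF, −78 °C; CH3CHO, −78 °C; sat. NH4Cl
Reagents that add atoms: acetaldehyde, CC=O
Why: Aldol addition of the lactone lithium enolate; both new stereocentres are removed in the next step, so no control is needed.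

**Step 9**
Reactants: 12 aldol adduct
Product: 14 (3E,5R)-5-{[tert-butyl(dimethyl)silyl]oxymethyl}-3-ethylideneoxolan-2-one, via secondary mesylate 13 (not isolated)
Conditions: MsCl, Et3N, CH2Cl2, 0 °C; then DBU, rt
Reagents that add atoms: methanesulfonyl chloride, CS(=O)(=O)Cl (its atoms stay in 13 and are lost on elimination)
Why: Mesylation and E1cB elimination give the conjugated alkylidene lactone, mainly as the more stable E isomer; the Z isomer is equally usable because step 13 erases this geometry.

**Step 10**
Reactants: 14 ethylidene lactone silyl ether
Product: 15 (3E,5R)-3-ethylidene-5-(hydroxymethyl)oxolan-2-one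
Conditions: HF·pyridine, THF, 0 °C → rt
Reagents that add atoms: none
Why: Fluoride cleavage of the primary silyl ether under non-basic conditions, so no alkoxide is formed that could add to the conjugated lactone or translactonise.

**Step 11**
Reactants: 15 alcohol
Product: 16 (3E,5R)-3-ethylidene-5-(iodomethyl)oxolan-2-one
Conditions: I2, PPh3, imidazole, CH2Cl2, 0 °C → rt
Reagents that add atoms: iodine, II
Why: Appel-type iodination of a primary alcohol through the alkoxyphosphonium salt; the stereocentre is not involved and the electron-poor alkene does not react with iodine.

**Step 12**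
Reactants: 16 iodide; 17 methyl acetoacetate
Product: 18 methyl 2-{[(2S,4E)-4-ethylidene-5-oxooxolan-2-yl]methyl}-3-oxobutanoate (both C2 epimers; the descriptor at the ring carbon changes by priority only)
Conditions: 17 (2 equiv), NaH (1.8 equiv), THF–DMF, 0 °C; then 16, 45 °C
Reagents that add atoms: none
Why: C-alkylation of the soft sodium enolate of a β-keto ester with a primary iodide forms C7–C8; excess 17 leaves no base stronger than its enolate. The lactone is already the conjugated isomer, so this base cannot isomerise it, and its trisubstituted alkene is a poor Michael acceptor.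

**Step 13**
Reactants: 18 keto ester lactone; 7 vinyl epoxy ester
Product: 19 methyl 5-{(2S,3S)-3-[(2S)-2-ethenyl-3-methylbut-3-en-1-yl]-2-methyloxiran-2-yl}-2-{[(2R)-4-ethenyl-5-oxooxolan-2-yl]methyl}-3,5-dioxopentanoate (seco diene; both epimers at C4 and C8)
Conditions: 18, LiN(iPr)2 (4.2 equiv), THF–DMPU, −78 °C; then 7 (0.9 equiv), −78 → −30 °C; AcOH in THF, −78 °C
Reagents that add atoms: none
Why: The amide base gives the trilithio species (C8 enolate, lactone dienolate by γ-deprotonation of the ethylidene group, C10 carbanion); its most basic carbon, C10, is acylated by ester 7 as in the Huckin–Weiler γ-acylation of β-keto ester dianions (Claisen condensation), and a fourth equivalent takes up the new diketone proton. With every lactone held as its dienolate, none is left to act as electrophile or proton source. Cold acetic acid then protonates the dienolate at C4 (the known kinetic α-protonation that deconjugates alkylidene lactones), which converts the ethylidene group into the vinyl group.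

**Step 14**
Reactants: 19 seco diene
Product: 20 β,γ-unsaturated macrocyclic lactone: carbocycle of 21 with C2=C3 in place of C3=C4 and a hydrogen on C4; (1S,6R,12S,13S); either C2=C3 geometry; both epimers at C4 and C8
Conditions: (H2IMes)(PCy3)Cl2Ru=CHPh (second-generation Grubbs catalyst, 10 mol %, added in portions), 1,4-benzoquinone (20 mol %), CH2Cl2 (1 mM), 40 °C, argon sparge
Reagents that add atoms: none
Why: Olefin metathesis by the Chauvin mechanism: after phosphine loss the ruthenium benzylidene exchanges onto one vinyl group, the new alkylidene adds across the other vinyl group to a ruthenacyclobutane, and cycloreversion releases the ring alkene and a ruthenium methylidene, with ethylene lost overall. The closest known reaction type is the macrocyclising ring-closing metathesis of a diene with two terminal alkenes. The one ring formed is the fourteen-membered carbocycle C1–C14, closed at C2=C3 by joining the internal carbons of the two vinyl groups; the lactone is left as a bridge across C4–C6. No stereocentre is created, and the C2=C3 geometry and C4 configuration are left free because step 15 removes both. The step needs site selectivity over the isopropenyl group, which could close a ring of the same size: that 1,1-disubstituted alkene loads the carbene much more slowly and would have to give a trisubstituted ring alkene, so the vinyl pair should win kinetically. It needs cyclisation over oligomerisation, which high dilution, portionwise catalyst and removal of ethylene favour, helped by the turn elements in the chain (lactone, oxirane, enolised diketone). It also needs the vinyl lactone to stay β,γ-unsaturated until the ring is closed; benzoquinone suppresses ruthenium hydride alkene migration and no base is present.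

**Step 15**
Reactants: 20 β,γ-unsaturated macrocyclic lactone
Product: 21 CNP0108136.1, (1R,6S,8S,12S,13S,3E)
Conditions: DBU (3 equiv), CH2Cl2, rt; pH 5 phosphate buffer work-up
Reagents that add atoms: none
Why: Base-mediated conjugation of a β,γ-unsaturated lactone: after forming the diketonate, DBU removes the doubly activated C4–H and the dienolate is protonated at C2 under equilibrating conditions, giving the thermodynamic alkylidene lactone with C2 anti to C20 (E); C1–H is not acidic, so C1 is untouched. The same medium equilibrates C8 through the β-keto ester enolate to the more stable epimer, taken to be (8S).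

## Compound list

1 | (S)-carvone | CC1=CC[C@@H](CC1=O)C(C)=C | starting material
2 | (1S,4S,6S)-1-methyl-4-(prop-1-en-2-yl)-7-oxabicyclo[4.1.0]heptan-2-one | C=C(C)[C@@H]1CC(=O)[C@@]2(C)O[C@H]2C1 | intermediate
3 | (1S,4R,6S)-3-hydroxy-1-methyl-4-(prop-1-en-2-yl)-7-oxabicyclo[4.1.0]heptan-2-one, both C3 epimers | C=C(C)[C@@H]1C(O)C(=O)[C@@]2(C)O[C@H]2C1 | intermediate
4 | methyl (2S,3S)-3-[(2R)-2-formyl-3-methylbut-3-en-1-yl]-2-methyloxirane-2-carboxylate | C=C(C)[C@H](C=O)C[C@@H]1O[C@]1(C)C(=O)OC | intermediate
5 | methyltriphenylphosphonium bromide | C[P+](c1ccccc1)(c1ccccc1)c1ccccc1.[Br-] | starting material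
6 | methylenetriphenylphosphorane | C=P(c1ccccc1)(c1ccccc1)c1ccccc1 | intermediate (not isolated)
7 | methyl (2S,3S)-3-[(2S)-2-ethenyl-3-methylbut-3-en-1-yl]-2-methyloxirane-2-carboxylate | C=C(C)[C@H](C=C)C[C@@H]1O[C@]1(C)C(=O)OC | intermediate
8 | D-glutamic acid | N[C@H](CCC(=O)O)C(=O)O | starting material
9 | (R)-5-oxooxolane-2-carboxylic acid | OC(=O)[C@H]1CCC(=O)O1 | intermediate
10 | (R)-5-(hydroxymethyl)oxolan-2-one | OC[C@H]1CCC(=O)O1 | intermediate
11 | (R)-5-{[tert-butyl(dimethyl)silyl]oxymethyl}oxolan-2-one | CC(C)(C)[Si](C)(C)OC[C@H]1CCC(=O)O1 | intermediate
12 | (5R)-5-{[tert-butyl(dimethyl)silyl]oxymethyl}-3-(1-hydroxyethyl)oxolan-2-one, diastereomer mixture | CC(O)C1C[C@H](CO[Si](C)(C)C(C)(C)C)OC1=O | intermediate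
13 | 1-[(5R)-5-{[tert-butyl(dimethyl)silyl]oxymethyl}-2-oxooxolan-3-yl]ethyl methanesulfonate | CC(OS(C)(=O)=O)C1C[C@H](CO[Si](C)(C)C(C)(C)C)OC1=O | intermediate (not isolated)
14 | (3E,5R)-5-{[tert-butyl(dimethyl)silyl]oxymethyl}-3-ethylideneoxolan-2-one | C/C=C1\C[C@H](CO[Si](C)(C)C(C)(C)C)OC1=O | intermediate
15 | (3E,5R)-3-ethylidene-5-(hydroxymethyl)oxolan-2-one | C/C=C1\C[C@H](CO)OC1=O | intermediate
16 | (3E,5R)-3-ethylidene-5-(iodomethyl)oxolan-2-one | C/C=C1\C[C@H](CI)OC1=O | intermediate
17 | methyl acetoacetate | CC(=O)CC(=O)OC | starting material
18 | methyl 2-{[(2S,4E)-4-ethylidene-5-oxooxolan-2-yl]methyl}-3-oxobutanoate, both C2 epimers | C/C=C1\C[C@H](CC(C(C)=O)C(=O)OC)OC1=O | intermediate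
19 | seco diene, methyl 5-{(2S,3S)-3-[(2S)-2-ethenyl-3-methylbut-3-en-1-yl]-2-methyloxiran-2-yl}-2-{[(2R)-4-ethenyl-5-oxooxolan-2-yl]methyl}-3,5-dioxopentanoate, both epimers at C4 and C8 | C=C(C)[C@H](C=C)C[C@@H]1O[C@]1(C)C(=O)CC(=O)C(C(=O)OC)C[C@H]2CC(C=C)C(=O)O2 | intermediate
20 | β,γ-unsaturated macrocyclic lactone, (1S,6R,12S,13S), C2=C3 of either geometry, both epimers at C4 and C8 | C=C(C)[C@@H]1C=CC2C[C@H](CC(C(=O)OC)C(=O)CC(=O)[C@@]3(C)O[C@H]3C1)OC2=O | intermediate
21 | CNP0108136.1, (1R,6S,8S,12S,13S,3E) | C=C(C)[C@@H]1C/C=C2\C[C@H](C[C@H](C(=O)OC)C(=O)CC(=O)[C@@]3(C)O[C@H]3C1)OC2=O | target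

## Step count and least certain steps

Total: 15 steps. Longest linear sequence: 11 steps (8 → 21, steps 5–15). The carvone branch contributes 4 steps before the coupling.

**Step 14 (key step).** Most likely to go wrong: oligomerisation in place of ring closure, because both vinyl groups are branched at the allylic carbon and load the carbene slowly. Second, competing closure onto the isopropenyl group, which gives a ring of the same size. Third, catalyst sequestration by the enolised diketone or alkene migration in the vinyl lactone.
Fallback (relay ring-closing metathesis), setting out from 4 and returning at 20: Wittig reaction of 4 with the ylide from hex-5-en-1-yl(triphenyl)phosphonium bromide should give relay triene ester F1. Coupling of F1 with 18 under the conditions of step 13 should give relay seco compound F2. With the same ruthenium catalyst the carbene loads at the unhindered terminal alkene of the relay arm, expels cyclopentene and is delivered directly onto C2, from where only the lactone vinyl group is within reach.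

**Step 13.** Most likely to go wrong: incomplete formation of the trilithio species, so that a neutral conjugated lactone remains as Michael acceptor and proton source. Second, acylation of the lactone dienolate in competition with C10. Third, partial γ-protonation on quench, which regenerates the ethylidene lactone.
Fallback (lactone masked as an acetal, so that only a plain β-keto ester dianion is needed), setting out from 14 and returning at 19: kinetic deconjugation of 14 (LiN(iPr)2, DMPU, then AcOH at −78 °C) gives vinyl lactone F3. Reduction with iBu2AlH gives lactol F4, and MeOH with pyridinium p-toluenesulfonate gives methyl acetal F5. Bu4NF gives alcohol F6 and I2/PPh3/imidazole gives iodide F7. Alkylation of 17 (NaH) gives acetal keto ester F8. Its dianion (NaH, then n-BuLi) is acylated by 7 to give acetal seco diene F9. Aqueous AcOH gives lactol seco diene F10, and Ag2CO3 on Celite oxidises the lactol to 19. No step after F3 exposes a vinyl lactone to base.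

**Step 4.** Most likely to go wrong: loss of configuration at C1, or migration of the isopropenyl alkene into conjugation, by enolisation of the aldehyde on contact with the basic ylide. This aldehyde is α-branched and β,γ-unsaturated.
Fallback, from 4 to 7 directly: non-basic titanium–zinc methylenation (CH2I2, Zn, Ti(OiPr)4, THF, rt), which proceeds through a gem-dimetallic methylene reagent and not an ylide, is selective for aldehydes over esters, and is mild toward the glycidic ester.

**Step 2.** Most likely to go wrong: addition of the enolate to the sulfonimine by-product, or base-induced opening of the oxirane before oxidation.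
Fallback (Rubottom sequence), setting out from 2 and returning at 3: trapping of the enolate as it forms (LiN(iPr)2 with Me3SiCl present, −78 °C) gives silyl enol ether F11. Dimethyldioxirane at −40 °C epoxidises the electron-rich enol ether in preference to the isopropenyl group, and a citric acid work-up releases 3.

**Step 15.** Most likely to go wrong: equilibration at C8 stopping at a mixture with the C8 epimer, since nothing but the relative stability of the two macrocycles decides it.
Fallback, setting out from the mixture of 21 and C8 epimer F12 and returning at 21: crystallisation-induced equilibration, in which the mixture is stirred with a catalytic amine base in a solvent from which 21 crystallises, so that the solid phase drains the equilibrium. If neither epimer crystallises, F12 is separated and resubmitted to the conditions of step 15.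

## Further compounds

F1 | step 14 | methyl (2S,3S)-2-methyl-3-[(2S,3Z)-2-(prop-1-en-2-yl)nona-3,8-dien-1-yl]oxirane-2-carboxylate | C=C(C)[C@H](/C=C\CCCC=C)C[C@@H]1O[C@]1(C)C(=O)OC
F2 | step 14 | methyl 5-{(2S,3S)-2-methyl-3-[(2S,3Z)-2-(prop-1-en-2-yl)nona-3,8-dien-1-yl]oxiran-2-yl}-2-{[(2R)-4-ethenyl-5-oxooxolan-2-yl]methyl}-3,5-dioxopentanoate | C=C(C)[C@H](/C=C\CCCC=C)C[C@@H]1O[C@]1(C)C(=O)CC(=O)C(C(=O)OC)C[C@H]2CC(C=C)C(=O)O2
F3 | step 13 | (5R)-5-{[tert-butyl(dimethyl)silyl]oxymethyl}-3-ethenyloxolan-2-one | C=CC1C[C@H](CO[Si](C)(C)C(C)(C)C)OC1=O
F4 | step 13 | (5R)-5-{[tert-butyl(dimethyl)silyl]oxymethyl}-3-ethenyloxolan-2-ol | C=CC1C[C@H](CO[Si](C)(C)C(C)(C)C)OC1O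
F5 | step 13 | tert-butyl{[(2R)-4-ethenyl-5-methoxyoxolan-2-yl]methoxy}dimethylsilane | C=CC1C[C@H](CO[Si](C)(C)C(C)(C)C)OC1OC
F6 | step 13 | [(2R)-4-ethenyl-5-methoxyoxolan-2-yl]methanol | C=CC1C[C@H](CO)OC1OC
F7 | step 13 | (5R)-3-ethenyl-5-(iodomethyl)-2-methoxyoxolane | C=CC1C[C@H](CI)OC1OC
F8 | step 13 | methyl 2-{[(2R)-4-ethenyl-5-methoxyoxolan-2-yl]methyl}-3-oxobutanoate | CC(=O)C(C(=O)OC)C[C@H]1CC(C=C)C(OC)O1
F9 | step 13 | methyl 5-{(2S,3S)-3-[(2S)-2-ethenyl-3-methylbut-3-en-1-yl]-2-methyloxiran-2-yl}-2-{[(2R)-4-ethenyl-5-methoxyoxolan-2-yl]methyl}-3,5-dioxopentanoate | C=C(C)[C@H](C=C)C[C@@H]1O[C@]1(C)C(=O)CC(=O)C(C(=O)OC)C[C@H]2CC(C=C)C(OC)O2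
F10 | step 13 | methyl 5-{(2S,3S)-3-[(2S)-2-ethenyl-3-methylbut-3-en-1-yl]-2-methyloxiran-2-yl}-2-{[(2R)-4-ethenyl-5-hydroxyoxolan-2-yl]methyl}-3,5-dioxopentanoate | C=C(C)[C@H](C=C)C[C@@H]1O[C@]1(C)C(=O)CC(=O)C(C(=O)OC)C[C@H]2CC(C=C)C(O)O2
F0 | step 4 | none | none
F11 | step 2 | trimethyl{[(1S,4S,6S)-1-methyl-4-(prop-1-en-2-yl)-7-oxabicyclo[4.1.0]hept-2-en-2-yl]oxy}silane | C=C(C)[C@@H]1C=C(O[Si](C)(C)C)[C@@]2(C)O[C@H]2C1
F12 | step 15 | C8 epimer of 21, (1R,6S,8R,12S,13S,3E) | C=C(C)[C@@H]1C/C=C2\C[C@H](C[C@@H](C(=O)OC)C(=O)CC(=O)[C@@]3(C)O[C@H]3C1)OC2=O
A1 | alternative 1 | E-alkylidene lactone carrying the epoxy ester arm and the ketal arm | C=C(C)[C@@H](C[C@@H]3O[C@]3(C)C(=O)OC)C/C=C2\C[C@H](CCC4(C)OCCO4)OC2=O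
A2 | alternative 1 | 2-methyl-2-{2-[(2S)-oxiran-2-yl]ethyl}-1,3-dioxolane | CC1(CC[C@H]2CO2)OCCO1
A3 | alternative 1 | methyl (2S,3S)-2-methyl-3-[(2S)-3-methyl-2-(2-oxoethyl)but-3-en-1-yl]oxirane-2-carboxylate | C=C(C)[C@@H](C[C@@H]1O[C@]1(C)C(=O)OC)CC=O
A4 | alternative 2 | macrocyclic epoxy ketone with C9 tert-butyldimethylsilyl ether | C=C(C)[C@@H]1C/C=C2\C[C@H](C[C@H](C(=O)OC)[C@@H](O[Si](C)(C)C(C)(C)C)CC(=O)[C@@]3(C)O[C@H]3C1)OC2=O
A5 | alternative 2 | seco α-chloro ketone with C13 aldehyde and C9 silyl ether | C=C(C)[C@@H](CC=O)C/C=C1\C[C@H](C[C@H](C(=O)OC)[C@@H](O[Si](C)(C)C(C)(C)C)CC(=O)C(C)Cl)OC1=O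
A6 | alternative 3 | isoxazole-bridged macrocyclic lactone | C=C(C)[C@@H]1C/C=C2\C[C@H](C[C@H](C(=O)OC)c4cc(on4)[C@@]3(C)O[C@H]3C1)OC2=O
A7 | alternative 3 | seco C9 aldoxime with ethynyl oxirane | C=C(C)[C@@H](C[C@@H]1O[C@]1(C)C#C)C/C=C2\C[C@H](C[C@@H](C=NO)C(=O)OC)OC2=O
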